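Remark on the chemistry: isoflavanone 15 is expected as a racemic mixture of C2/C3 diastereomers and is carried on unseparated, because both centres disappear in step 10; commercial 2,4,6-trihydroxyacetophenone monohydrate is assumed to be dried before use.

## The problem

Lupalbigenin (17) is a 3-arylchromen-4-one. Ring A is a phloroglucinol-type benzene with hydroxyls at C5 and C7 and a prenyl group at C6, fused to the 4-pyranone ring C; ring B, a 4'-hydroxy-3'-prenylphenyl group, sits on C3. The target has no stereocentre. The only stereocentres of the route are the transient C2 and C3 of isoflavanone 15, which control nothing and are erased on aromatisation. The real selectivity problem is regiochemical: the prenyl group must end at C6 and not at C8, and these positions differ only in which of the two oxygens ortho to the acyl carbon becomes O1. The two prenyl groups are the fragile part. Acid closes them onto a neighbouring phenol to give 2,2-dimethylchromans, and quinone oxidants, halogens and hydrogenation all attack them, so ring C cannot be aromatised by oxidation and the phenols cannot be freed by strong acid or hydrogenolysis. The feature that opens the key step is C2: it is a formyl-level carbon between O1 and C3, the same oxidation level as the methylene carbon of a methoxymethyl ether on O1. Such an ether already holds C2 with its bond to O1 and a spare methoxy leaving group; only the C2–C3 bond is missing, and a carbenoid at C3 can make it by C–H insertion. The phenol that receives the methoxymethyl group is thereby fixed as O1, so the C6/C8 question becomes a question of which phenol is left free at one defined stage.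

## Retrosynthesis

**17 back to 15.** No skeletal bond is cut at first. The three O–H bonds of 17 are traced to O–Si bonds in isoflavone 16, and the C2=C3 double bond of 16 to a C2–OMe/C3–H pair in the 2-methoxyisoflavanone 15. A free hydroxyl ortho to the acyl group would capture a carbenoid by O–H insertion, so the phenols must stay masked until the end. An isoflavanone without the C2 oxygen would need a dehydrogenation that the prenyl groups would not survive. The forward steps ask only for a base-induced β-elimination and a fluoride desilylation.

**15 back to 14 (key disconnection, C2–C3).** The neighbouring cuts are O1–C2 and C3–C1'. The first is the classical closure of a 2-hydroxydeoxybenzoin with a one-carbon electrophile. The second is coupling of a 3-halochromone, which needs a halogenation in the presence of prenyl alkenes. Cutting C2–C3 is preferred because C2 is then already present in the precursor as the methylene of the protecting group on O1. Diazoketone 14 is open between the two arenes, has no stereocentre and differs from a plain deoxybenzoin only by the diazo group. The forward reaction must insert a dirhodium carbenoid into the acetal C–H bond through a six-membered transition state, and not attack the O1 lone pair or any other site.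

**14 back to 13 (C3=N2).** The diazo group is traced to the methylene of deoxybenzoin 13. This methylene lies between an aryl and an aroyl group and should accept direct diazo transfer with an amidine base, with no activating group to add and remove.

**13 back to 12 and 4 (C3–C1').** The alternative cut, C4–C4a, would mean acylating a ring A organometallic with an enolisable ring B arylacetyl electrophile, or a Lewis-acid acylation that the prenyl groups forbid. Cutting C3–C1' divides the molecule into methyl ketone 12 and aryl bromide 4, two fragments of similar size that each carry one prenyl group. The forward step is a palladium-catalysed mono-α-arylation of a hindered methyl ketone under a base mild enough for aryl silyl ethers.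

**12 back to 5 and 7 (ring A).** The O–CH2OMe bond of 12 is cut to phenol 11. In 11 the prenyl group is para to the free hydroxyl, so the aryl–CH2 bond is traced through two consecutive [3,3] shifts (via dienones 9 and 10) to the O-prenyl ether 8. This is the step that settles C6 against C8: the oxygen that delivers the prenyl group emerges as the only free phenol, it alone receives the methoxymethyl group, and the carbon para to it becomes C6. Direct C-prenylation of 5 or 6 would go ortho to a free hydroxyl and leave the three oxygens to be told apart by sterics alone. Ether 8 comes from phenol 6 and prenol 7, and 6 from 2,4,6-trihydroxyacetophenone 5 by silylation of the two hydroxyls that are not to become O1. The silylation must stop at two groups, and the rearrangement must run through to the para position.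

**4 back to 1 and 2 (ring B).** The aryl–prenyl bond of 4 is cut to 4-bromophenol 1 and prenyl bromide 2, by way of phenol 3. The bromine blocks the para position during ortho C-alkylation and later serves as the handle for the coupling with 12.

## Roads not taken

Alternative 1: Both aryl–prenyl bonds (C6–C1'' and C3'–C1''') are cut at once, back to the 5,4'-bis(2-methylbut-3-en-2-yl) ether A2, which would be made from genistein A3 after silylation of the 7-hydroxyl. Heating A2, optionally with Eu(fod)3 (trivalent europium), should cause two aromatic [3,3] shifts that place normal prenyl groups at C6 and C3' and free both phenols, giving 7-O-triisopropylsilyl-lupalbigenin A1; desilylation ends the synthesis. The merits are real: the isoflavone skeleton is bought, both prenyl groups arrive in one operation, and the whole route is roughly half as long as the chosen one. The weak points lie in making A2 and in the fate of the ring A shift. The 5-hydroxyl of A3 is chelated to C4=O and peri-hindered, the worst position for a tertiary allyl ether, and tertiary aryl ethers ionise easily under heat or Lewis acid. The dienone formed at C6 can tautomerise as wanted or shift on to C8. The liberated phenols sit next to prenyl groups at high temperature, where chroman formation begins. In step count Alternative 1 is clearly better. The chosen plan sets against it that its single sigmatropic step starts from a primary prenyl ether of an acetophenone, a closely precedented substrate type, that it never has to etherify the chelated hydroxyl with a tertiary group, and that C6 against C8 is decided by a rearrangement whose outcome is fixed by which oxygen carries the prenyl group.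

Alternative 2: Ring A is cut at C8–C8a and C4a–C5 into the 1-methoxy-2-prenyl-1,3-bis(trimethylsilyloxy)butadiene A5 and the bromoalkynone A6, which already carries ring B. Cycloaddition followed by loss of methanol and silyl groups should give the bromo-deoxybenzoin A4, with the prenyl group between two hydroxyls and bromine where O1 must later be attached. The position of the ring A prenyl group is fixed by the construction of the diene, which is as secure as the rearrangement used in the chosen plan, and the route is convergent. The weaknesses are the partners and the sequel. A5 is a moisture-sensitive, fully substituted ketene acetal. A6 has an acidic methylene between an arene and a halo-ynone and is prone to isomerise. A4 still lacks C2 and the C8a–O1 bond, so a formylation and a copper-mediated C–O closure at a hindered bromide must follow. The ring B methoxymethyl ether must finally be removed with acid next to free ortho-prenyl phenols. The chosen plan is shorter after the key step (two mild steps against four or more) and uses only bench-stable intermediates up to the diazoketone. Alternative 2 avoids a diazo compound, which is an advantage in handling on scale.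

Alternative 3: Ring B is cut at C1'–C2' and C5'–C6' into the 3-ethynylchromone A8 and the 2-silyloxy-3-prenylbutadiene A9. A [4+2] cycloaddition, thermal or with CoBr2(dppe) reduced by zinc in the presence of ZnI2, should give the cyclohexa-1,4-diene A7. Dehydrogenation to the arene and removal of the silyl and methoxymethyl groups would follow. The plan is convergent, the alkyne delivers a ring only one oxidation step from aromatic, and A8 is available from a 3-iodochromone by alkynylation. Its weak points are three. The regiochemistry of a 2,3-disubstituted diene with two similar directing groups is not reliably "para". The diene A7 must be aromatised with an oxidant in the presence of two prenyl groups, the very operation the chosen plan is designed to avoid. And the ring A problem is untouched, since A8 needs the 6-prenyl pattern to be made by other means and then loses its methoxymethyl groups under acid beside that prenyl group. Alternative 3 is the more convergent plan and uses no diazo chemistry. The chosen plan sets against it that ring C is closed and aromatised with no oxidant and no acid after the prenyl groups are in place.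

Key step: step 9

Step 1
Reactants: 1 4-bromophenol; 2 1-bromo-3-methylbut-2-ene (prenyl bromide)
Product: 3 4-bromo-2-(3-methylbut-2-enyl)phenol
Conditions: NaH, toluene, 0 °C to rt
Reagents that add atoms: none
Why: Ortho-selective C-alkylation of a sodium phenoxide in a non-polar solvent, where the tight ion pair shields oxygen and delivers the allylic halide to the ortho carbon; the para position is blocked by bromine.

Step 2
Reactants: 3 4-bromo-2-(3-methylbut-2-enyl)phenol
Product: 4 [4-bromo-2-(3-methylbut-2-enyl)phenoxy]triisopropylsilane
Conditions: TIPSCl, imidazole, DMF, rt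
Reagents that add atoms: triisopropylsilyl chloride, CC(C)[Si](Cl)(C(C)C)C(C)C
Why: Standard silyl ether formation on a phenol; the triisopropylsilyl group is chosen because it tolerates the basic coupling in step 7 and falls to fluoride at the end.

Step 3
Reactants: 5 1-(2,4,6-trihydroxyphenyl)ethanone (2,4,6-trihydroxyacetophenone)
Product: 6 1-[2-hydroxy-4,6-bis(triisopropylsilyloxy)phenyl]ethanone
Conditions: TIPSCl (2.2 equiv), imidazole, DMAP (cat.), DMF, 0 °C to rt
Reagents that add atoms: triisopropylsilyl chloride, CC(C)[Si](Cl)(C(C)C)C(C)C
Why: Chemoselective bis-silylation: the para hydroxyl and one of the two equivalent ortho hydroxyls react, while the last one stays locked in the hydrogen bond to the ketone, as in the usual bis-protection of phloroacetophenone.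

Step 4
Reactants: 6 1-[2-hydroxy-4,6-bis(triisopropylsilyloxy)phenyl]ethanone; 7 3-methylbut-2-en-1-ol (prenol)
Product: 8 1-[2-(3-methylbut-2-enyloxy)-4,6-bis(triisopropylsilyloxy)phenyl]ethanone
Conditions: PPh3, DIAD, THF, 0 °C to rt
Reagents that add atoms: none
Why: Mitsunobu etherification of the acidic, chelated phenol with a primary allylic alcohol; the neutral conditions spare the aryl silyl ethers and avoid C-alkylation.

Step 5
Reactants: 8 1-[2-(3-methylbut-2-enyloxy)-4,6-bis(triisopropylsilyloxy)phenyl]ethanone
Product: 11 1-[6-hydroxy-3-(3-methylbut-2-enyl)-2,4-bis(triisopropylsilyloxy)phenyl]ethanone, via Claisen ortho-dienone 9 (not isolated), via Cope para-dienone 10 (not isolated)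
Conditions: PhNEt2, 200 °C, sealed tube
Reagents that add atoms: none
Why: Aromatic Claisen rearrangement to the ortho carbon (racemic dienone 9) followed by a Cope shift to the para carbon (dienone 10) and enolisation, the para-Claisen sequence known for 2-prenyloxy-4,6-dialkoxyacetophenones; the double allylic inversion returns a normal prenyl group, and the oxygen that carried it is left as the only free phenol.

Step 6
Reactants: 11 1-[6-hydroxy-3-(3-methylbut-2-enyl)-2,4-bis(triisopropylsilyloxy)phenyl]ethanone
Product: 12 1-[6-(methoxymethoxy)-3-(3-methylbut-2-enyl)-2,4-bis(triisopropylsilyloxy)phenyl]ethanone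
Conditions: NaH, MOMCl, THF, 0 °C to rt
Reagents that add atoms: chloromethyl methyl ether, COCCl
Why: O-Alkylation of the sodium phenoxide (Williamson-type acetal formation); the phenol is far more acidic than the methyl ketone, and the silyl ethers are meta to the phenoxide and cannot migrate to it.

Step 7
Reactants: 12 1-[6-(methoxymethoxy)-3-(3-methylbut-2-enyl)-2,4-bis(triisopropylsilyloxy)phenyl]ethanone; 4 [4-bromo-2-(3-methylbut-2-enyl)phenoxy]triisopropylsilane
Product: 13 1-[6-(methoxymethoxy)-3-(3-methylbut-2-enyl)-2,4-bis(triisopropylsilyloxy)phenyl]-2-[3-(3-methylbut-2-enyl)-4-(triisopropylsilyloxy)phenyl]ethanone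
Conditions: Pd2(dba)3 (cat.), Xantphos, K3PO4, toluene, 90 °C
Reagents that add atoms: none
Why: Palladium-catalysed α-arylation of a methyl ketone (Buchwald–Hartwig type): oxidative addition of 4 to zerovalent palladium, enolate binding and reductive elimination; the wide-bite-angle ligand and the more acidic product favour mono-arylation, K3PO4 spares the aryl silyl ethers, and trisubstituted alkenes do not undergo Heck insertion.

Step 8
Reactants: 13 1-[6-(methoxymethoxy)-3-(3-methylbut-2-enyl)-2,4-bis(triisopropylsilyloxy)phenyl]-2-[3-(3-methylbut-2-enyl)-4-(triisopropylsilyloxy)phenyl]ethanone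
Product: 14 2-diazo-1-[6-(methoxymethoxy)-3-(3-methylbut-2-enyl)-2,4-bis(triisopropylsilyloxy)phenyl]-2-[3-(3-methylbut-2-enyl)-4-(triisopropylsilyloxy)phenyl]ethanone
Conditions: p-ABSA, DBU, MeCN/CH2Cl2, 0 °C to rt
Reagents that add atoms: 4-acetamidobenzenesulfonyl azide, CC(=O)Nc1ccc(cc1)S(=O)(=O)N=[N+]=[N-]
Why: Regitz diazo transfer: the methylene between aryl and aroyl is acidic enough for DBU, the enolate attacks the terminal azide nitrogen and the triazene collapses to diazoketone and sulfonamide, the standard route to α-aryl-α-diazoketones from benzyl ketones.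

Step 9
Reactants: 14 2-diazo-1-[6-(methoxymethoxy)-3-(3-methylbut-2-enyl)-2,4-bis(triisopropylsilyloxy)phenyl]-2-[3-(3-methylbut-2-enyl)-4-(triisopropylsilyloxy)phenyl]ethanone
Product: 15 2-methoxy-6-(3-methylbut-2-enyl)-3-[3-(3-methylbut-2-enyl)-4-(triisopropylsilyloxy)phenyl]-5,7-bis(triisopropylsilyloxy)chroman-4-one (racemic, mixture of cis and trans isomers at C2/C3)
Conditions: Rh2(OAc)4 (1 mol%), CH2Cl2, rt, slow addition of 14
Reagents that add atoms: none
Why: Rh2(OAc)4 (divalent rhodium) expels N2 from 14 and leaves an electrophilic carbenoid at C3 that is stabilised by the electron-rich ring B as donor and the aroyl group as acceptor. The carbenoid inserts into one of the two hydridic C–H bonds of the O1–CH2–OMe carbon in a concerted, asynchronous three-centre process with hydride-transfer character, forming C2–C3 and releasing the catalyst. Ring C closes in a 1,6-insertion through a six-membered transition state made up of C3, C4, C4a, C8a, O1 and C2, so the pyranone ring is completed by a C–C bond and not by a C–O bond. The closest known reaction type is the dirhodium-carboxylate-catalysed insertion of 2-alkoxyaryl diazoketones into the C–H bond next to the ether oxygen, which gives chroman-4-ones, together with carbenoid insertion into acetal C–H bonds. C2 and C3 are new stereocentres, but the catalyst is achiral and the substrate has no other stereocentre, so 15 is racemic; the cyclic transition state should favour the cis isomer, C3 can epimerise, and neither centre needs control because both are removed in step 10. The selectivity that matters is site selectivity: the only other oxygen ortho to the acyl group carries a triisopropylsilyl group whose unactivated C–H bonds could be reached only through seven- or eight-membered transition states, and the prenyl groups and the ring B silyl ether are meta or para to the reacting positions and cannot be spanned. Chemoselectivity over attack of the O1 lone pair on the carbenoid (oxonium ylide, then 1,2-shift of the CH2OMe group to a benzofuran-3-one) is favoured by the donor-stabilised, less electrophilic carbenoid, by the carboxylate ligands, by the doubly activated acetal C–H bond and by slow addition in a non-coordinating solvent.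

Step 10
Reactants: 15 2-methoxy-6-(3-methylbut-2-enyl)-3-[3-(3-methylbut-2-enyl)-4-(triisopropylsilyloxy)phenyl]-5,7-bis(triisopropylsilyloxy)chroman-4-one
Product: 16 6-(3-methylbut-2-enyl)-3-[3-(3-methylbut-2-enyl)-4-(triisopropylsilyloxy)phenyl]-5,7-bis(triisopropylsilyloxy)chromen-4-one
Conditions: DBU, CH2Cl2, rt
Reagents that add atoms: none
Why: E1cB β-elimination: C3–H is benzylic and α to the ketone, and the enolate expels methoxide from C2 (or opens to the phenoxide, which recloses by addition–elimination), both paths ending at the conjugated 4-pyranone; it is the O-methyl counterpart of the dehydration of 2-hydroxyisoflavanones, and both stereocentres vanish.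

Step 11
Reactants: 16 6-(3-methylbut-2-enyl)-3-[3-(3-methylbut-2-enyl)-4-(triisopropylsilyloxy)phenyl]-5,7-bis(triisopropylsilyloxy)chromen-4-one
Product: 17 lupalbigenin, 5,7-dihydroxy-3-[4-hydroxy-3-(3-methylbut-2-enyl)phenyl]-6-(3-methylbut-2-enyl)chromen-4-one
Conditions: TBAF, AcOH, THF, 0 °C to rt
Reagents that add atoms: none
Why: Fluoride cleavage of the three aryl silyl ethers, driven by Si–F bond formation; acetic acid buffers the phenoxides, and nothing acidic or oxidising touches the prenyl groups.

Compound list

1 | 4-bromophenol | Oc1ccc(Br)cc1 | starting material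
2 | 1-bromo-3-methylbut-2-ene (prenyl bromide) | CC(C)=CCBr | starting material
3 | 4-bromo-2-(3-methylbut-2-enyl)phenol | CC(C)=CCc1cc(Br)ccc1O | intermediate
4 | [4-bromo-2-(3-methylbut-2-enyl)phenoxy]triisopropylsilane | CC(C)=CCc1cc(Br)ccc1O[Si](C(C)C)(C(C)C)C(C)C | intermediate
5 | 1-(2,4,6-trihydroxyphenyl)ethanone | CC(=O)c1c(O)cc(O)cc1O | starting material
6 | 1-[2-hydroxy-4,6-bis(triisopropylsilyloxy)phenyl]ethanone | CC(=O)c1c(O)cc(O[Si](C(C)C)(C(C)C)C(C)C)cc1O[Si](C(C)C)(C(C)C)C(C)C | intermediate
7 | 3-methylbut-2-en-1-ol (prenol) | CC(C)=CCO | starting material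
8 | 1-[2-(3-methylbut-2-enyloxy)-4,6-bis(triisopropylsilyloxy)phenyl]ethanone | CC(=O)c1c(OCC=C(C)C)cc(O[Si](C(C)C)(C(C)C)C(C)C)cc1O[Si](C(C)C)(C(C)C)C(C)C | intermediate
9 | 2-acetyl-6-(2-methylbut-3-en-2-yl)-3,5-bis(triisopropylsilyloxy)cyclohexa-2,4-dien-1-one (racemic, not isolated) | CC(=O)C1=C(O[Si](C(C)C)(C(C)C)C(C)C)C=C(O[Si](C(C)C)(C(C)C)C(C)C)C(C(C)(C)C=C)C1=O | intermediate
10 | 2-acetyl-4-(3-methylbut-2-enyl)-3,5-bis(triisopropylsilyloxy)cyclohexa-2,5-dien-1-one (racemic, not isolated) | CC(=O)C1=C(O[Si](C(C)C)(C(C)C)C(C)C)C(CC=C(C)C)C(O[Si](C(C)C)(C(C)C)C(C)C)=CC1=O | intermediate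
11 | 1-[6-hydroxy-3-(3-methylbut-2-enyl)-2,4-bis(triisopropylsilyloxy)phenyl]ethanone | CC(=O)c1c(O)cc(O[Si](C(C)C)(C(C)C)C(C)C)c(CC=C(C)C)c1O[Si](C(C)C)(C(C)C)C(C)C | intermediate
12 | 1-[6-(methoxymethoxy)-3-(3-methylbut-2-enyl)-2,4-bis(triisopropylsilyloxy)phenyl]ethanone | CC(=O)c1c(OCOC)cc(O[Si](C(C)C)(C(C)C)C(C)C)c(CC=C(C)C)c1O[Si](C(C)C)(C(C)C)C(C)C | intermediate
13 | 1-[6-(methoxymethoxy)-3-(3-methylbut-2-enyl)-2,4-bis(triisopropylsilyloxy)phenyl]-2-[3-(3-methylbut-2-enyl)-4-(triisopropylsilyloxy)phenyl]ethanone | COCOc1cc(O[Si](C(C)C)(C(C)C)C(C)C)c(CC=C(C)C)c(O[Si](C(C)C)(C(C)C)C(C)C)c1C(=O)Cc1ccc(O[Si](C(C)C)(C(C)C)C(C)C)c(CC=C(C)C)c1 | intermediate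
14 | 2-diazo-1-[6-(methoxymethoxy)-3-(3-methylbut-2-enyl)-2,4-bis(triisopropylsilyloxy)phenyl]-2-[3-(3-methylbut-2-enyl)-4-(triisopropylsilyloxy)phenyl]ethanone | COCOc1cc(O[Si](C(C)C)(C(C)C)C(C)C)c(CC=C(C)C)c(O[Si](C(C)C)(C(C)C)C(C)C)c1C(=O)C(=[N+]=[N-])c1ccc(O[Si](C(C)C)(C(C)C)C(C)C)c(CC=C(C)C)c1 | intermediate
15 | 2-methoxy-6-(3-methylbut-2-enyl)-3-[3-(3-methylbut-2-enyl)-4-(triisopropylsilyloxy)phenyl]-5,7-bis(triisopropylsilyloxy)chroman-4-one (racemic, cis/trans mixture at C2/C3) | COC1Oc2cc(O[Si](C(C)C)(C(C)C)C(C)C)c(CC=C(C)C)c(O[Si](C(C)C)(C(C)C)C(C)C)c2C(=O)C1c1ccc(O[Si](C(C)C)(C(C)C)C(C)C)c(CC=C(C)C)c1 | intermediate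
16 | 6-(3-methylbut-2-enyl)-3-[3-(3-methylbut-2-enyl)-4-(triisopropylsilyloxy)phenyl]-5,7-bis(triisopropylsilyloxy)chromen-4-one | CC(C)=CCc1cc(-c2coc3cc(O[Si](C(C)C)(C(C)C)C(C)C)c(CC=C(C)C)c(O[Si](C(C)C)(C(C)C)C(C)C)c3c2=O)ccc1O[Si](C(C)C)(C(C)C)C(C)C | intermediate
17 | lupalbigenin, 5,7-dihydroxy-3-[4-hydroxy-3-(3-methylbut-2-enyl)phenyl]-6-(3-methylbut-2-enyl)chromen-4-one | CC(C)=CCc1cc(-c2coc3cc(O)c(CC=C(C)C)c(O)c3c2=O)ccc1O | target

Total step count: 11. Longest linear sequence: 9 steps (5 to 17, steps 3 to 11); the ring B branch (steps 1 and 2) joins at step 7.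

Steps least certain to work

Step 9 (key step). The most likely failure is chemoselectivity. The carbenoid may be captured by the lone pair of the aryl ether oxygen, and the resulting oxonium ylide would pass on its CH2OMe group by a 1,2-shift, closing a five-membered instead of a six-membered ring. Hydride abstraction from the acetal carbon without C–C bond formation is a second possible diversion. The fallback closes ring C in the classical way; it sets out from 13 and returns at 16. The methoxymethyl group of 13 would be removed with ZnBr2 and propane-1-thiol in CH2Cl2 to give 1-[6-hydroxy-3-(3-methylbut-2-enyl)-2,4-bis(triisopropylsilyloxy)phenyl]-2-[3-(3-methylbut-2-enyl)-4-(triisopropylsilyloxy)phenyl]ethanone F1. Heating F1 with N,N-dimethylformamide dimethyl acetal in toluene should give 3-(dimethylamino)-1-[6-hydroxy-3-(3-methylbut-2-enyl)-2,4-bis(triisopropylsilyloxy)phenyl]-2-[3-(3-methylbut-2-enyl)-4-(triisopropylsilyloxy)phenyl]prop-2-en-1-one F2. The free phenol of F2 then adds to the enaminone and expels dimethylamine, giving 16.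

Step 7. Two processes threaten it: slow coupling of the doubly ortho-substituted ketone enolate, and transfer or loss of the silyl group on the neighbouring oxygen once the enolate is formed at 90 °C. The fallback makes the C3–C1' bond on the diazo compound instead of the enolate; it sets out from 12 and 4 and returns at 14, skipping 13. Ketone 12 would be deprotonated at −78 °C with LiN(SiMe3)2 and trifluoroacetylated with 2,2,2-trifluoroethyl trifluoroacetate to give 4,4,4-trifluoro-1-[6-(methoxymethoxy)-3-(3-methylbut-2-enyl)-2,4-bis(triisopropylsilyloxy)phenyl]butane-1,3-dione F3. Detrifluoroacetylative diazo transfer with methanesulfonyl azide and Et3N would give 2-diazo-1-[6-(methoxymethoxy)-3-(3-methylbut-2-enyl)-2,4-bis(triisopropylsilyloxy)phenyl]ethanone F4. Bromide 4 would be converted by copper-catalysed halogen exchange (CuI, NaI, a 1,2-diamine ligand, dioxane) into [4-iodo-2-(3-methylbut-2-enyl)phenoxy]triisopropylsilane F5. Palladium-catalysed C–H arylation of the acyldiazomethane F4 with F5 (Pd(PPh3)4, Ag2CO3, Et3N, toluene, rt) would then give 14 without any heated enolate.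

Step 5. The rearrangement may stop after the first shift, with dienone 9 enolising to the ortho 1,1-dimethylallyl phenol, because the para carbon lies between two bulky silyloxy groups; thermal loss of a silyl group is a lesser risk. The fallback gives up the rearrangement and relies on steric differentiation; it sets out from 5 and 2 and returns at 12. Ketone 5 would be C-prenylated with 2 in aqueous KOH at 0 °C to give 1-[2,4,6-trihydroxy-3-(3-methylbut-2-enyl)phenyl]ethanone F6. The non-chelated 4-hydroxyl would be silylated first (TIPSCl, imidazole) to give 1-[2,6-dihydroxy-3-(3-methylbut-2-enyl)-4-(triisopropylsilyloxy)phenyl]ethanone F7. One equivalent of chloromethyl methyl ether with i-Pr2NEt should then react at the chelated hydroxyl that has no prenyl neighbour, giving 1-[2-hydroxy-6-(methoxymethoxy)-3-(3-methylbut-2-enyl)-4-(triisopropylsilyloxy)phenyl]ethanone F8. Forced silylation of the last hydroxyl (TIPSOTf, 2,6-lutidine) returns to 12. The regiochemistry of this detour rests on sterics only, which is why it is the fallback and not the route.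

Step 1. O-Alkylation, double alkylation and acid-induced closure of the product to a chroman during work-up may erode the C-alkylation. The fallback builds the side chain in stages; it sets out from 1 and returns at 3. O-Allylation of 1 (allyl bromide, K2CO3, acetone) would give 1-bromo-4-(prop-2-enyloxy)benzene F9. Thermal Claisen rearrangement would give 4-bromo-2-(prop-2-enyl)phenol F10. Cross-metathesis of F10 with 2-methylbut-2-ene and the second-generation Grubbs catalyst would give 3.

Further compounds

F1 | step 9 | 1-[6-hydroxy-3-(3-methylbut-2-enyl)-2,4-bis(triisopropylsilyloxy)phenyl]-2-[3-(3-methylbut-2-enyl)-4-(triisopropylsilyloxy)phenyl]ethanone | Oc1cc(O[Si](C(C)C)(C(C)C)C(C)C)c(CC=C(C)C)c(O[Si](C(C)C)(C(C)C)C(C)C)c1C(=O)Cc1ccc(O[Si](C(C)C)(C(C)C)C(C)C)c(CC=C(C)C)c1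
F2 | step 9 | 3-(dimethylamino)-1-[6-hydroxy-3-(3-methylbut-2-enyl)-2,4-bis(triisopropylsilyloxy)phenyl]-2-[3-(3-methylbut-2-enyl)-4-(triisopropylsilyloxy)phenyl]prop-2-en-1-one (alkene geometry not defined) | CN(C)C=C(C(=O)c1c(O)cc(O[Si](C(C)C)(C(C)C)C(C)C)c(CC=C(C)C)c1O[Si](C(C)C)(C(C)C)C(C)C)c1ccc(O[Si](C(C)C)(C(C)C)C(C)C)c(CC=C(C)C)c1
F3 | step 7 | 4,4,4-trifluoro-1-[6-(methoxymethoxy)-3-(3-methylbut-2-enyl)-2,4-bis(triisopropylsilyloxy)phenyl]butane-1,3-dione | COCOc1cc(O[Si](C(C)C)(C(C)C)C(C)C)c(CC=C(C)C)c(O[Si](C(C)C)(C(C)C)C(C)C)c1C(=O)CC(=O)C(F)(F)F
F4 | step 7 | 2-diazo-1-[6-(methoxymethoxy)-3-(3-methylbut-2-enyl)-2,4-bis(triisopropylsilyloxy)phenyl]ethanone | COCOc1cc(O[Si](C(C)C)(C(C)C)C(C)C)c(CC=C(C)C)c(O[Si](C(C)C)(C(C)C)C(C)C)c1C(=O)C=[N+]=[N-]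
F5 | step 7 | [4-iodo-2-(3-methylbut-2-enyl)phenoxy]triisopropylsilane | CC(C)=CCc1cc(I)ccc1O[Si](C(C)C)(C(C)C)C(C)C
F6 | step 5 | 1-[2,4,6-trihydroxy-3-(3-methylbut-2-enyl)phenyl]ethanone | CC(=O)c1c(O)cc(O)c(CC=C(C)C)c1O
F7 | step 5 | 1-[2,6-dihydroxy-3-(3-methylbut-2-enyl)-4-(triisopropylsilyloxy)phenyl]ethanone | CC(=O)c1c(O)cc(O[Si](C(C)C)(C(C)C)C(C)C)c(CC=C(C)C)c1O
F8 | step 5 | 1-[2-hydroxy-6-(methoxymethoxy)-3-(3-methylbut-2-enyl)-4-(triisopropylsilyloxy)phenyl]ethanone | CC(=O)c1c(OCOC)cc(O[Si](C(C)C)(C(C)C)C(C)C)c(CC=C(C)C)c1O
F9 | step 1 | 1-bromo-4-(prop-2-enyloxy)benzene | C=CCOc1ccc(Br)cc1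
F10 | step 1 | 4-bromo-2-(prop-2-enyl)phenol | C=CCc1cc(Br)ccc1O
A1 | alternative 1 | 5-hydroxy-3-[4-hydroxy-3-(3-methylbut-2-enyl)phenyl]-6-(3-methylbut-2-enyl)-7-(triisopropylsilyloxy)chromen-4-one | CC(C)=CCc1cc(-c2coc3cc(O[Si](C(C)C)(C(C)C)C(C)C)c(CC=C(C)C)c(O)c3c2=O)ccc1O
A2 | alternative 1 | 5-(2-methylbut-3-en-2-yloxy)-3-[4-(2-methylbut-3-en-2-yloxy)phenyl]-7-(triisopropylsilyloxy)chromen-4-one | C=CC(C)(C)Oc1ccc(-c2coc3cc(O[Si](C(C)C)(C(C)C)C(C)C)cc(OC(C)(C)C=C)c3c2=O)cc1
A3 | alternative 1 | genistein, 5,7-dihydroxy-3-(4-hydroxyphenyl)chromen-4-one | O=c1c(-c2ccc(O)cc2)coc2cc(O)cc(O)c12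
A4 | alternative 2 | 1-[6-bromo-2,4-dihydroxy-3-(3-methylbut-2-enyl)phenyl]-2-[4-(methoxymethoxy)-3-(3-methylbut-2-enyl)phenyl]ethanone | O=C(Cc1ccc(OCOC)c(CC=C(C)C)c1)c1c(Br)cc(O)c(CC=C(C)C)c1O
A5 | alternative 2 | 1-methoxy-2-(3-methylbut-2-enyl)-1,3-bis(trimethylsilyloxy)buta-1,3-diene | COC(O[Si](C)(C)C)=C(CC=C(C)C)C(=C)O[Si](C)(C)C
A6 | alternative 2 | 4-bromo-1-[4-(methoxymethoxy)-3-(3-methylbut-2-enyl)phenyl]but-3-yn-2-one | BrC#CC(=O)Cc1ccc(OCOC)c(CC=C(C)C)c1
A7 | alternative 3 | 3-[4-(tert-butyldimethylsilyloxy)-3-(3-methylbut-2-enyl)cyclohexa-1,4-dien-1-yl]-5,7-bis(methoxymethoxy)-6-(3-methylbut-2-enyl)chromen-4-one | COCOc1cc2occ(C3=CCC(O[Si](C)(C)C(C)(C)C)=C(CC=C(C)C)C3)c(=O)c2c(OCOC)c1CC=C(C)C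
A8 | alternative 3 | 3-ethynyl-5,7-bis(methoxymethoxy)-6-(3-methylbut-2-enyl)chromen-4-one | C#Cc1coc2cc(OCOC)c(CC=C(C)C)c(OCOC)c2c1=O
A9 | alternative 3 | 2-(tert-butyldimethylsilyloxy)-3-(3-methylbut-2-enyl)buta-1,3-diene | C=C(O[Si](C)(C)C(C)(C)C)C(=C)CC=C(C)C
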